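**Retrosynthetic overview**
- The target is C2-symmetric. In carotenoid numbering, the centre of its retro-decaene is the E,E-diene C14=C15–C15'=C14' around the single bond C15–C15'. This array is the reduced form of a but-2-yne-1,4-diol, HO–C14–C15≡C15'–C14'–OH, so C15 and C15' can come from acetylene.
- Disconnection 1: central diene ⇒ C40 yne-1,4-diol (hydride reductive elimination). Disconnection 2: C14–C15 and C15'–C14' ⇒ two molecules of one silylated C19 pentaenal plus acetylene as its bis(bromomagnesium) salt.
- C19 pentaenal ⇒ C14 trienal + C5 phosphonate (C10=C11). C14 trienal ⇒ C11 dienal + C3 phosphonate (C8=C9). C11 dienal ⇒ ethynyl carbinol (Meyer–Schuster, C6=C7) ⇒ silylated (S)-hydroxy enone + acetylene.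
- No ring is formed. Both trimethylcyclohexene rings are bought as ketoisophorone, and the only stereocentre of each half (C3, S) is set in step 1.

Key step: step 11

Assumption: carotenoid numbering is used for all positions (C1 gem-dimethyl carbon, C3 carbinol, C4=C5, C6 ring carbon bearing the chain, C7 to C15, primes for the second half), and every polyene from 10 onwards is handled under argon, in dim light and away from acid.

**Step 1**
Reactants: 1 ketoisophorone (2,6,6-trimethylcyclohex-2-ene-1,4-dione)
Product: 2 (4S)-4-hydroxy-2,6,6-trimethylcyclohex-2-en-1-one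
Conditions: RuCl[(S,S)-TsDPEN](p-cymene) (0.5 mol %), KOH (1 mol %), i-PrOH, 20 °C
Reagents that add atoms: none
Why: Noyori-type asymmetric transfer hydrogenation reduces only the open C4 carbonyl, because the C1 carbonyl is flanked by the quaternary carbon and the methyl-bearing alkene carbon, and with the alkenyl arm in the place of the aryl group of the usual aryl ketone model the (S,S)-ligand should deliver hydride to the face that gives the 4S carbinol, the later C3 (the mirror-image ligand is equally available should the sense prove opposite).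

**Step 2**
Reactants: 2 (4S)-4-hydroxy-2,6,6-trimethylcyclohex-2-en-1-one
Product: 3 (4S)-4-(tert-butyldimethylsilyloxy)-2,6,6-trimethylcyclohex-2-en-1-one
Conditions: TBSCl, imidazole, DMF, 0 °C to rt
Reagents that add atoms: tert-butyldimethylsilyl chloride, CC(C)(C)[Si](C)(C)Cl
Why: Standard imidazole-promoted silylation of a secondary allylic alcohol masks the hydroxyl against the later organometallic and hydride reagents and blocks tautomerisation of the 4-hydroxy enone to the saturated diketone, and since the C–O bond is untouched the configuration is kept.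

**Step 3**
Reactants: 3 (4S)-4-(tert-butyldimethylsilyloxy)-2,6,6-trimethylcyclohex-2-en-1-one; 4 acetylene
Product: 6 (4S)-4-(tert-butyldimethylsilyloxy)-1-ethynyl-2,6,6-trimethylcyclohex-2-en-1-ol (C1 epimers), via lithium acetylide 5 (not isolated)
Conditions: 4 (excess), n-BuLi, THF, −78 °C; then 3, −78 to 0 °C; H2O
Reagents that add atoms: none
Why: In this 1,2-addition of monolithium acetylide to a hindered enone carbonyl without α-hydrogen, the small hard nucleophile should reach C1 at low temperature faster than it abstracts the γ-hydrogen at the silyloxy carbon, so the S centre is kept, and the new tertiary carbinol, formed without control, is erased in step 4.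

**Step 4**
Reactants: 6 (4S)-4-(tert-butyldimethylsilyloxy)-1-ethynyl-2,6,6-trimethylcyclohex-2-en-1-ol
Product: 7 (2E)-2-[(4S)-4-(tert-butyldimethylsilyloxy)-2,6,6-trimethylcyclohex-2-en-1-ylidene]acetaldehyde (C11 dienal, 6E)
Conditions: VO(OSiPh3)3 (5 mol %), Ph3SiOH (10 mol %), xylene, 130 °C
Reagents that add atoms: none
Why: The Meyer–Schuster rearrangement runs through the vanadate ester, whose [3,3] shift gives an allenyl vanadate that tautomerises irreversibly to the enal, so any reversible 1,3-shift of the hydroxyl into the ring drains back; the Rupe pathway is closed because neither carbon flanking the carbinol bears hydrogen, and equilibration at this temperature should favour the 6E isomer, in which the formyl carbon avoids the in-plane C5 methyl and sits between the two C1 methyls.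

**Step 5**
Reactants: 7 C11 dienal; 8 triethyl 2-phosphonopropionate
Product: 10 ethyl (2E,4E)-4-[(4S)-4-(tert-butyldimethylsilyloxy)-2,6,6-trimethylcyclohex-2-en-1-ylidene]-2-methylbut-2-enoate (C14 ester), via sodium phosphonate carbanion 9 (not isolated)
Conditions: 8 (1.1 equiv), NaH (1.05 equiv), THF, 0 °C; then 7, 0 °C to rt
Reagents that add atoms: none
Why: Horner–Wadsworth–Emmons olefination with a stabilised α-methyl phosphonate places the ester trans to C7 (8E), and the anion is pre-formed with a slight deficit of base so that no strong base meets the vinylogously acidic C3–H of 7.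

**Step 6**
Reactants: 10 C14 ester
Product: 11 (2E,4E)-4-[(4S)-4-(tert-butyldimethylsilyloxy)-2,6,6-trimethylcyclohex-2-en-1-ylidene]-2-methylbut-2-en-1-ol (C14 alcohol)
Conditions: i-Bu2AlH (2.3 equiv), CH2Cl2, −78 °C; aq. potassium sodium tartrate
Reagents that add atoms: none
Why: Low-temperature 1,2-reduction of a conjugated ester with i-Bu2AlH stops at the allylic alcohol and leaves the silyl ether and the triene untouched.

**Step 7**
Reactants: 11 C14 alcohol
Product: 12 (2E,4E)-4-[(4S)-4-(tert-butyldimethylsilyloxy)-2,6,6-trimethylcyclohex-2-en-1-ylidene]-2-methylbut-2-enal (C14 trienal)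
Conditions: activated MnO2 (excess), CH2Cl2, rt
Reagents that add atoms: none
Why: Heterogeneous MnO2 oxidation is selective for allylic primary alcohols and neutral, so the double-bond geometries and the silyl ether are retained.

**Step 8**
Reactants: 12 C14 trienal; 13 ethyl (E)-4-(diethoxyphosphoryl)-2-methylbut-2-enoate
Product: 15 ethyl (2E,4E,6E,8E)-8-[(4S)-4-(tert-butyldimethylsilyloxy)-2,6,6-trimethylcyclohex-2-en-1-ylidene]-2,6-dimethylocta-2,4,6-trienoate (C19 ester), via lithium phosphonate carbanion 14 (not isolated)
Conditions: 13 (1.15 equiv), LiN(SiMe3)2 (1.1 equiv), THF, −78 °C; then 12, −78 to 0 °C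
Reagents that add atoms: none
Why: In this vinylogous Horner–Wadsworth–Emmons olefination the allylic phosphonate anion reacts at the carbon next to phosphorus, giving the new C10=C11 bond as E, while C12=C13 keeps the E geometry of the reagent, which is also the more stable form of the anion.

**Step 9**
Reactants: 15 C19 ester
Product: 16 (2E,4E,6E,8E)-8-[(4S)-4-(tert-butyldimethylsilyloxy)-2,6,6-trimethylcyclohex-2-en-1-ylidene]-2,6-dimethylocta-2,4,6-trien-1-ol (C19 alcohol)
Conditions: i-Bu2AlH (2.3 equiv), CH2Cl2, −78 °C; aq. potassium sodium tartrate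
Reagents that add atoms: none
Why: This is the same 1,2-reduction of a conjugated ester as in step 6, and a non-acidic work-up protects the ionisable pentaenylic alcohol.

**Step 10**
Reactants: 16 C19 alcohol
Product: 17 (2E,4E,6E,8E)-8-[(4S)-4-(tert-butyldimethylsilyloxy)-2,6,6-trimethylcyclohex-2-en-1-ylidene]-2,6-dimethylocta-2,4,6-trienal (silylated C19 pentaenal)
Conditions: activated MnO2 (excess), CH2Cl2, rt
Reagents that add atoms: none
Why: MnO2 oxidation of a polyenylic primary alcohol is fast and neutral and should deliver the all-E aldehyde without touching C3.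

**Step 11**
Reactants: 4 acetylene (one equivalent); 17 silylated C19 pentaenal (two equivalents)
Product: 19 C40 15,15'-yne-14,14'-diol bis(tert-butyldimethylsilyl ether) (C14 and C14' epimers unassigned), via ethyne-1,2-diylbis(magnesium bromide) 18 (not isolated)
Conditions: 4 (1.0 equiv, titrated THF solution), EtMgBr (2.05 equiv), Et2O–THF, 20 to 40 °C until gas evolution ends; then 17 (2.0 equiv) in toluene, 0 to 40 °C; sat. aq. NH4Cl, 0 °C
Reagents that add atoms: none
Why: Each C–Mg bond of 18 adds through a magnesium-coordinated carbonyl to the formyl carbon C14 of one molecule of 17, the first addition leaving a bromomagnesium alkoxide that still carries the second acetylide terminus and the second addition completing C14–C15≡C15'–C14'. The closest known reaction type is the two-directional addition of the acetylene bis-Grignard reagent to two α-methyl polyenals, the C19 + C2 + C19 pattern of carotenoid assembly. No ring closes, both cyclohexene rings arriving intact from 1. The new carbinol centres C14 and C14' have no controlling element and form as epimers, which is harmless because both become sp2 carbons in step 12, and C3 and C3' are remote and untouched. The step needs 1,2- over conjugate addition and double over single addition: the hard magnesium acetylide takes the aldehyde carbon, the least hindered and most electrophilic site, since the vinylogous positions C12, C10, C8, C6 and C4 are weakly polarised, and the 2:1 stoichiometry with a reagent pre-formed from a measured amount of acetylene secures the second addition. Because two enantioenriched halves are joined, residual R material is diverted mainly to the 3R,3'S diastereomer, which can be removed later by crystallisation.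

**Step 12**
Reactants: 19 C40 yne-diol bis(silyl ether)
Product: 21 (3S,3'S)-eschscholtzxanthin bis(tert-butyldimethylsilyl ether) (mainly 14E,14'E; C14=C15 and C15'=C14' written unassigned), via allenyl carbinol 20 (not isolated)
Conditions: LiAlH4 (4 equiv), THF, 0 to 50 °C; Na2SO4·10H2O, 0 °C
Reagents that add atoms: none
Why: In the Whiting reductive elimination, alkoxyaluminate-directed trans-hydroalumination puts hydride on C15 and aluminium on C15', β-elimination of the C14' oxygen gives allenyl carbinol 20, and a second internal hydride delivery to C15' with SN2' loss of the C14 oxygen gives the C14=C15–C15'=C14' diene, both departures being eased by the pentaenylic position of the carbinols, while silyl ethers and the unpolarised polyene are inert to LiAlH4.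

**Step 13**
Reactants: 21 bis(silyl ether)
Product: 22 (3S,3'S)-eschscholtzxanthin as a mixture of C14=C15 and C15'=C14' geometrical isomers
Conditions: Bu4NF (3 equiv), THF, rt
Reagents that add atoms: none
Why: Fluoride-driven Si–O cleavage works without acid, which matters because the C3 and C3' carbinols are allylic to the whole dodecaene and ionise easily, and the C–O bonds are not broken, so both S centres are kept.

**Step 14**
Reactants: 22 isomer mixture
Product: 23 (3S,3'S,all-E)-eschscholtzxanthin (target)
Conditions: EtOH, reflux, argon, dark; slow cooling and crystallisation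
Reagents that add atoms: none
Why: In this thermal E/Z equilibration of a carotenoid polyene, a Z bond at C14=C15 presses a C13 substituent against the C15'=C14' unit (hindered cis), so heating should funnel the isomers, including any 6Z material, to the all-E form, whose lower solubility lets crystallisation drive the equilibrium and reject the 3R,3'S diastereomer.

**Compound list**
1 | ketoisophorone (2,6,6-trimethylcyclohex-2-ene-1,4-dione) | CC1=CC(=O)CC(C)(C)C1=O | starting material
2 | (4S)-4-hydroxy-2,6,6-trimethylcyclohex-2-en-1-one | CC1=C[C@@H](O)CC(C)(C)C1=O | intermediate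
3 | (4S)-4-(tert-butyldimethylsilyloxy)-2,6,6-trimethylcyclohex-2-en-1-one | CC1=C[C@@H](O[Si](C)(C)C(C)(C)C)CC(C)(C)C1=O | intermediate
4 | acetylene | C#C | starting material
5 | lithium acetylide (not isolated) | [Li]C#C | intermediate
6 | (4S)-4-(tert-butyldimethylsilyloxy)-1-ethynyl-2,6,6-trimethylcyclohex-2-en-1-ol, C1 epimers | CC1=C[C@@H](O[Si](C)(C)C(C)(C)C)CC(C)(C)C1(O)C#C | intermediate
7 | (2E)-2-[(4S)-4-(tert-butyldimethylsilyloxy)-2,6,6-trimethylcyclohex-2-en-1-ylidene]acetaldehyde | CC1=C[C@@H](O[Si](C)(C)C(C)(C)C)CC(C)(C)\C1=C/C=O | intermediate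
8 | triethyl 2-phosphonopropionate | CCOC(=O)C(C)P(=O)(OCC)OCC | starting material
9 | sodium salt of the carbanion of 8 (not isolated) | CCOC(=O)[C-](C)P(=O)(OCC)OCC.[Na+] | intermediate
10 | ethyl (2E,4E)-4-[(4S)-4-(tert-butyldimethylsilyloxy)-2,6,6-trimethylcyclohex-2-en-1-ylidene]-2-methylbut-2-enoate | CC1=C[C@@H](O[Si](C)(C)C(C)(C)C)CC(C)(C)\C1=C/C=C(C)/C(=O)OCC | intermediate
11 | (2E,4E)-4-[(4S)-4-(tert-butyldimethylsilyloxy)-2,6,6-trimethylcyclohex-2-en-1-ylidene]-2-methylbut-2-en-1-ol | CC1=C[C@@H](O[Si](C)(C)C(C)(C)C)CC(C)(C)\C1=C/C=C(C)/CO | intermediate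
12 | (2E,4E)-4-[(4S)-4-(tert-butyldimethylsilyloxy)-2,6,6-trimethylcyclohex-2-en-1-ylidene]-2-methylbut-2-enal | CC1=C[C@@H](O[Si](C)(C)C(C)(C)C)CC(C)(C)\C1=C/C=C(C)/C=O | intermediate
13 | ethyl (E)-4-(diethoxyphosphoryl)-2-methylbut-2-enoate | CCOC(=O)/C(C)=C/CP(=O)(OCC)OCC | starting material
14 | lithium salt of the carbanion of 13 (not isolated) | CCOC(=O)/C(C)=C/[CH-]P(=O)(OCC)OCC.[Li+] | intermediate
15 | ethyl (2E,4E,6E,8E)-8-[(4S)-4-(tert-butyldimethylsilyloxy)-2,6,6-trimethylcyclohex-2-en-1-ylidene]-2,6-dimethylocta-2,4,6-trienoate | CC1=C[C@@H](O[Si](C)(C)C(C)(C)C)CC(C)(C)\C1=C/C=C(C)/C=C/C=C(C)/C(=O)OCC | intermediate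
16 | (2E,4E,6E,8E)-8-[(4S)-4-(tert-butyldimethylsilyloxy)-2,6,6-trimethylcyclohex-2-en-1-ylidene]-2,6-dimethylocta-2,4,6-trien-1-ol | CC1=C[C@@H](O[Si](C)(C)C(C)(C)C)CC(C)(C)\C1=C/C=C(C)/C=C/C=C(C)/CO | intermediate
17 | (2E,4E,6E,8E)-8-[(4S)-4-(tert-butyldimethylsilyloxy)-2,6,6-trimethylcyclohex-2-en-1-ylidene]-2,6-dimethylocta-2,4,6-trienal (silylated C19 pentaenal) | CC1=C[C@@H](O[Si](C)(C)C(C)(C)C)CC(C)(C)\C1=C/C=C(C)/C=C/C=C(C)/C=O | intermediate
18 | ethyne-1,2-diylbis(magnesium bromide) (not isolated) | Br[Mg]C#C[Mg]Br | intermediate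
19 | C40 15,15'-yne-14,14'-diol bis(tert-butyldimethylsilyl ether): but-2-yne-1,4-diol bearing at C1 and C4 the all-E 7-[(4S)-4-silyloxy-2,6,6-trimethylcyclohex-2-en-1-ylidene]-1,5-dimethylhepta-1,3,5-trienyl group, carbinol epimers unassigned | CC1=C[C@@H](O[Si](C)(C)C(C)(C)C)CC(C)(C)\C1=C/C=C(C)/C=C/C=C(C)/C(O)C#CC(O)/C(C)=C/C=C/C(C)=C/C=C1/C(C)=C[C@@H](O[Si](C)(C)C(C)(C)C)CC1(C)C | intermediate
20 | C40 14-hydroxy-15,15',14'-allene bis(silyl ether), present as its aluminium alkoxide and drawn as the free alcohol, carbinol and allene axis unassigned (not isolated) | CC1=C[C@@H](O[Si](C)(C)C(C)(C)C)CC(C)(C)\C1=C/C=C(C)/C=C/C=C(C)/C(O)C=C=C/C(C)=C/C=C/C(C)=C/C=C1/C(C)=C[C@@H](O[Si](C)(C)C(C)(C)C)CC1(C)C | intermediate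
21 | (3S,3'S)-eschscholtzxanthin bis(tert-butyldimethylsilyl ether), C14=C15 and C15'=C14' unassigned (mainly E,E) | CC1=C[C@@H](O[Si](C)(C)C(C)(C)C)CC(C)(C)\C1=C/C=C(C)/C=C/C=C(C)/C=CC=C/C(C)=C/C=C/C(C)=C/C=C1/C(C)=C[C@@H](O[Si](C)(C)C(C)(C)C)CC1(C)C | intermediate
22 | (3S,3'S)-eschscholtzxanthin, C14=C15 and C15'=C14' unassigned (isomer mixture) | CC1=C[C@@H](O)CC(C)(C)\C1=C/C=C(C)/C=C/C=C(C)/C=CC=C/C(C)=C/C=C/C(C)=C/C=C1/C(C)=C[C@@H](O)CC1(C)C | intermediate
23 | (3S,3'S,all-E)-eschscholtzxanthin, (3S,3'S)-4',5'-didehydro-4,5'-retro-β,β-carotene-3,3'-diol | CC1=C[C@@H](O)CC(C)(C)\C1=C/C=C(C)/C=C/C=C(C)/C=C/C=C/C(C)=C/C=C/C(C)=C/C=C1/C(C)=C[C@@H](O)CC1(C)C | target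

**Totals and risks**

Total step count: 14. Longest linear sequence: 14 steps (1 to 23); compounds 4, 8 and 13 are bought.

Steps most likely to fail:

1. **Step 11.**
   - Risk: the poorly soluble bis-Grignard reagent may stall after the first addition or disproportionate to the mono-Grignard reagent, and the pentaenylic carbinols may ionise on work-up.
   - Fallback: this sets out from 17 and returns at 19, building the same two bonds one after the other. One portion of 17 is treated with ethynylmagnesium bromide (HC≡CMgBr, from 4 and EtMgBr, THF, 0 °C) to give the C21 propargylic alcohol F1. F1 is converted with two equivalents of n-BuLi (THF, −78 °C) into its soluble O,C-dilithio derivative, and a second portion of 17 is added to give 19.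

2. **Step 12.**
   - Risk: the reduction may stop at the ene-diol stage. Hydride may enter at remote polyene positions with a shift of the double-bond pattern. The new double bonds may also form with poor E selectivity.
   - Fallback: this sets out from 19 and returns at 21. Semihydrogenation of the alkyne (H2, Pd/CaCO3–Pb(OAc)2, quinoline, toluene) gives the (15Z)-ene-14,14'-diol F2. Low-valent titanium made from TiCl3 and LiAlH4 in THF then effects the known 1,4-reductive elimination of a 2-ene-1,4-diol to the 1,3-diene 21.

3. **Step 4.**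
   - Risk: the hydroxyl may shift competitively into the ring, the material may degrade at the temperature the vanadate needs, and the geometry of the exocyclic C6=C7 bond may be poorly controlled.
   - Fallback: this sets out from 3 and returns at 7.
     - Lithium ethoxyacetylide (ethoxyacetylene, n-BuLi, THF, −78 °C) adds to 3 to give the ethoxyalkynyl carbinol F3.
     - The electron-rich alkyne of F3 rearranges at room temperature with Sc(OTf)3 (cat., CH2Cl2–EtOH) to the ethyl ylideneacetate F4, whose 6E isomer is separated.
     - i-Bu2AlH (CH2Cl2, −78 °C) gives the allylic alcohol F5, and MnO2 oxidises it to 7.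

**Further compounds**
F1 | step 11 | (4E,6E,8E,10E)-10-[(4S)-4-(tert-butyldimethylsilyloxy)-2,6,6-trimethylcyclohex-2-en-1-ylidene]-4,8-dimethyldeca-4,6,8-trien-1-yn-3-ol (C21 propargylic alcohol, carbinol unassigned) | CC1=C[C@@H](O[Si](C)(C)C(C)(C)C)CC(C)(C)\C1=C/C=C(C)/C=C/C=C(C)/C(O)C#C
F2 | step 12 | C40 (15Z)-ene-14,14'-diol bis(tert-butyldimethylsilyl ether), carbinol epimers unassigned | CC1=C[C@@H](O[Si](C)(C)C(C)(C)C)CC(C)(C)\C1=C/C=C(C)/C=C/C=C(C)/C(O)/C=C\C(O)/C(C)=C/C=C/C(C)=C/C=C1/C(C)=C[C@@H](O[Si](C)(C)C(C)(C)C)CC1(C)C
F3 | step 4 | (4S)-4-(tert-butyldimethylsilyloxy)-1-(ethoxyethynyl)-2,6,6-trimethylcyclohex-2-en-1-ol, C1 epimers | CC1=C[C@@H](O[Si](C)(C)C(C)(C)C)CC(C)(C)C1(O)C#COCC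
F4 | step 4 | ethyl (2E)-2-[(4S)-4-(tert-butyldimethylsilyloxy)-2,6,6-trimethylcyclohex-2-en-1-ylidene]acetate | CC1=C[C@@H](O[Si](C)(C)C(C)(C)C)CC(C)(C)\C1=C/C(=O)OCC
F5 | step 4 | (2E)-2-[(4S)-4-(tert-butyldimethylsilyloxy)-2,6,6-trimethylcyclohex-2-en-1-ylidene]ethanol | CC1=C[C@@H](O[Si](C)(C)C(C)(C)C)CC(C)(C)\C1=C/CO
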